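The target, on the list of suspects, forms when one open intermediate meets one second intermediate, and each open intermediate that goes to homo product or side product is a turnover lost. The useful count is therefore turnovers won over turnovers lost.

| setting | north-west | south | flask |
|---|---|---|---|
| starting material | 1.5 M | 1.5 M | 1.5 M |
| partner | 1 equiv | 1.5 equiv | 2.00 equiv |
| remark | run made earlier | run made earlier |  |
| time |  |  | 8.0 h |

| run | time / h | target / % | homo product / % |
|---|---|---|---|
| north-west | 0.833 | 3.5 | 1.8 |
| north-west | 2.00 | 8.4 | 6.8 |
| north-west | 4.00 | 11.3 | 6.1 |
| north-west | 10.0 | 10.8 | 5.0 |
| south | 0.833 | 5.5 | 3.4 |
| south | 2.00 | 11.9 | 4.5 |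
| south | 4.00 | 16.5 | 4.0 |
| south | 10.0 | 16.4 | 6.1 |

(each reading ± 1 percentage point)

- amount of target in the flask at 8.0 h, in percent of the starting material charged
- amount of homo product in the flask at 8.0 h, in percent of the starting material charged
- amount of side product in the flask at 8.0 h, in percent of the starting material charged
- concentration of second intermediate at 8.0 h, in M

- percentages count the starting material that a species holds: one homo product counts as two
- on the list of suspects stand: starting material <-> open intermediate; partner -> second intermediate; open intermediate + second intermediate -> target; 2 open intermediate -> homo product; open intermediate -> side product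

Read the target columns from the bottom. The north-west run stands at 11.3% at 4.00 h and 10.8% at 10.0 h, and the south run at 16.5% and 16.4% at those times. Against a scatter of 1 percentage point these pairs read as plateaus, with means of 11.1% and 16.4%, and the asked 8.0 h lies between those two times.

Let S be target over the rest of the charge at the plateau, and c_D the molar partner charge. Suppose second intermediate stands near c_D. Open intermediate then has a pseudo-first-order road to target, with a rate proportional to c_D, beside a first-order road to side product, and, homo product set aside, S/c_D should hold steady. The readings give 0.0828 L mol⁻¹ for the north-west run and 0.0875 L mol⁻¹ for the south run. Their mean, g = 0.0852 L mol⁻¹, is a reading, with the scatter of those plateaus, of the selectivity factor per molar of partner.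

For the flask, c_D is 3.00 M, so this reckoning gives S = 0.255 and target 20.3%. If the partner is fully converted and each turnover to target uses one second intermediate, the flask ends with 2.69 M of second intermediate by this reckoning.

The forecast says “Target yield scales with partner, with mild saturation”. It gives target 21% (19% to 23%), homo product 4.5%, side product 74% and second intermediate 2.65 M. Its target is slightly above the reckoning here.

The flask gives target 20.5%, homo product 4.56%, side product 74.9% and second intermediate 2.69 M.

    starting material ⇌ open intermediate (K = 20.0, k = 3.40 h⁻¹)
    partner → second intermediate (k = 1.30 h⁻¹)
    open intermediate + second intermediate → target (k = 0.110 L mol⁻¹ h⁻¹)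
    2 open intermediate → homo product (k = 0.0410 L mol⁻¹ h⁻¹)
    open intermediate → side product (k = 0.770 h⁻¹)

At 0.533 h the flask's open intermediate goes to side product 4.8 times as fast as to target. The flask's result corresponds to S/c_D = 0.0860 L mol⁻¹, beside g = 0.0852 L mol⁻¹. The neighbour flask with 0.60 M of starting material and the same equivalents has c_D = 1.20 M, so g gives S = 0.102 and target 9.27%. That neighbour holds 10.3% target.

The runs are calculated for substances that don't exist, noise included.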